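**Retrosynthetic overview**
1. Rings A and B (hydroxy-oxepane and methylenecyclohexane, left half) are closed last: target ⇒ a (3S,6S,7S)-2,3:6,7-diepoxy-10-ene chain hanging on the finished right half, cyclised by one epoxide-opening/cation–olefin cascade that ends by loss of a C10-methyl proton.
2. The right half is adjusted before that: C3' ketone ⇐ C3' carbinol, oxidised while the left carbinol does not yet exist; axial C10' acetate ⇐ C10' ketone + MeCeCl2, then Ac2O.
3. Rings D and C (oxepane and cyclohexanone, right half) ⇐ an earlier cascade on the same linear chain, the right-hand diepoxide closing onto a C10'=C11' silyl enol ether.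
4. Linear C29 chain ⇐ C12–C13 Michael union of lithiated farnesyl phenyl sulfone with a diepoxy vinyl ketone; the trapped enolate is the cascade terminator, and the sulfone shields C10=C11 during the later epoxidation before it is removed.
5. Building blocks ⇐ geranylacetone and (2E,6E)-farnesol. Ring order: D and C together (step 5), then A and B together (step 10).

Atom labels: squalene-type numbering from each gem-dimethyl end; left half C2 (CMe2), C3 (carbinol), C6 (quaternary ring-fusion C), C7 (ring-fusion CH–O), C10, C11; linker C12 (left) and C13; right half the same with primes. Target: 3S,6S,7S,11R,6'S,7'S,10'R,11'S.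

Assumption: the L-fructose-derived Shi ketone (the enantiomer of the usual D-fructose catalyst) is purchased and used as a catalyst.

**Step 1**
Reactants: 1 geranylacetone
Product: 2 (5S,6S,9S)-5,6:9,10-diepoxy-6,10-dimethylundecan-2-one
Conditions: L-fructose-derived Shi ketone (0.6 equiv), KHSO5 (as Oxone, 2KHSO5·KHSO4·K2SO4), K2CO3, Bu4NHSO4, MeCN–CH2(OMe)2–aq. Na2B4O7 buffer (pH 10.5), 0 °C
Reagents that add atoms: potassium peroxymonosulfate, [K+].[O-]S(=O)(=O)OO
Why: Shi asymmetric epoxidation, in which the chiral dioxirane epoxidises both electron-rich trisubstituted alkenes through the spiro transition state on the face opposite to that used by the D-fructose catalyst, setting C6' and C7' (S,S) and C3' (S) while the methyl ketone is inert.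

**Step 2**
Reactants: 2 (5S,6S,9S)-5,6:9,10-diepoxy-6,10-dimethylundecan-2-one
Product: 6 (6S,7S,10S)-6,7:10,11-diepoxy-7,11-dimethyldodec-1-en-3-one, via lithium enolate 3 (not isolated), via Mannich base 4 (not isolated), via ammonium iodide 5 (not isolated)
Conditions: LiN(i-Pr)2, THF, −78 °C; CH2=NMe2+ I−, −78 → 23 °C; MeI, CH2Cl2, 23 °C; NaHCO3 (aq), 23 °C
Reagents that add atoms: N,N-dimethylmethyleneiminium iodide (Eschenmoser's salt), C=[N+](C)C.[I-]
Why: Kinetic deprotonation at the methyl group, Mannich reaction, N-methylation and E1cB loss of trimethylamine give the vinyl ketone (α-methylenation) without touching the epoxides, and no stereocentre is formed.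

**Step 3**
Reactants: 7 (2E,6E)-farnesol
Product: 9 (2E,6E)-farnesyl phenyl sulfone, via farnesyl bromide 8 (not isolated)
Conditions: PBr3, Et2O, 0 °C; then PhSO2Na, DMF, 23 °C
Reagents that add atoms: sodium benzenesulfinate, [Na+].[O-]S(=O)c1ccccc1
Why: SN2 bromination of the allylic alcohol followed by SN2 S-alkylation of the sulfinate keeps the E,E geometry, and no stereocentre is formed.

**Step 4**
Reactants: 9 (2E,6E)-farnesyl phenyl sulfone; 6 (6S,7S,10S)-6,7:10,11-diepoxy-7,11-dimethyldodec-1-en-3-one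
Product: 12 triethylsilyl (Z)-enol ether of the C12–C13 Michael adduct (linear C29 chain), via lithiated sulfone 10 (not isolated), via lithium enolate 11 (not isolated)
Conditions: n-BuLi, THF–HMPA (5:1), −78 °C; add 6, −78 °C; Et3SiCl, Et3N, −78 → 0 °C
Reagents that add atoms: chlorotriethylsilane, CC[Si](Cl)(CC)CC
Why: Michael addition with enolate trapping, in which the allylic sulfone anion attacks through its α-carbon (the γ-carbon is fully substituted and HMPA favours 1,4-addition) to form C12–C13 and an enolate on the C11' side only, fixed by O-silylation; C12 is formed as both epimers and is cleared in step 8.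

**Step 5**
Reactants: 12 triethylsilyl (Z)-enol ether of the Michael adduct
Product: 13 (3'S,6'S,7'S,11'S)-3'-(triethylsilyloxy) trans-fused oxepane–cyclohexan-10'-one (rings D and C) carrying the 12-(phenylsulfonyl) farnesyl-derived triene chain at C11'
Conditions: Et3SiOTf (0.2 equiv), 2,6-di-tert-butyl-4-methylpyridine, CH2Cl2, −78 °C; Et3N quench
Reagents that add atoms: none
Why: Biomimetic epoxide-opening cascade (tandem oxa-/carbacyclisation through a bicyclic epoxonium ion) in which the silylated C2'–C3' epoxide is opened at C2' by the oxygen of the C6'–C7' epoxide and the epoxonium is opened at C6' with inversion by C11' of the enol ether in a chair transition state, giving the trans-fused rings with C3' and C7' retained and the C11' chain equatorial (an epimerisable α-centre, also the thermodynamic one), while the released silyl triflate carries the chain and the sulfone-deactivated C10=C11 alkene stays out.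

**Step 6**
Reactants: 13 bicyclic C10' ketone triethylsilyl ether
Product: 16 (3'S,6'S,7'S,10'R,11'S)-10'-acetoxy-10'-methyl-3'-hydroxy bicycle with the sulfonyl triene chain, via dichlorocerium alkoxide 14 (not isolated), via triethylsilyl ether acetate 15 (not isolated)
Conditions: MeLi, CeCl3, THF, −78 °C; Ac2O, −78 → 23 °C; pyridinium p-toluenesulfonate, MeOH, 23 °C
Reagents that add atoms: methyllithium, [Li]C; acetic anhydride, CC(=O)OC(C)=O
Why: Organocerium 1,2-addition (non-basic MeCeCl2, so neither the ketone nor the sulfone is deprotonated) occurs from the equatorial face because the axial approach is blocked by the 1,3-diaxial C6' methyl group, giving the axial alkoxide (10'R) that is acylated in the flask, and acid methanolysis then removes the silyl ether.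

**Step 7**
Reactants: 16 hydroxy acetate with sulfonyl triene chain
Product: 17 (3S,6S,7S)-2,3:6,7-diepoxide of 16 (C10=C11 alkene and sulfone intact)
Conditions: L-fructose-derived Shi ketone (0.6 equiv), KHSO5 (as Oxone), K2CO3, Bu4NHSO4, MeCN–CH2(OMe)2–aq. Na2B4O7 buffer (pH 10.5), 0 °C
Reagents that add atoms: potassium peroxymonosulfate, [K+].[O-]S(=O)(=O)OO
Why: Shi epoxidation with the same catalyst converts the two remote trisubstituted alkenes into the (3S,6S,7S) epoxides, while the C10=C11 alkene is protected by the electron-withdrawing and bulky allylic sulfone.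

**Step 8**
Reactants: 17 diepoxy allylic sulfone
Product: 18 desulfonylated (10E)-diepoxy-ene hydroxy acetate
Conditions: Pd(PPh3)4 (10 mol %), NaBH4, THF–i-PrOH, 0 → 23 °C
Reagents that add atoms: none
Why: Palladium-catalysed allylic hydrogenolysis (reductive desulfonylation), in which zerovalent palladium ionises the allylic sulfone to a π-allyl complex and hydride is delivered to the less substituted terminus C12, keeps the E-trisubstituted C10=C11 alkene, and NaBH4 opens neither the trisubstituted epoxides nor the tertiary acetate; the C12 stereocentre disappears.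

**Step 9**
Reactants: 18 diepoxy-ene hydroxy acetate
Product: 19 C3' ketone (oxepanone ring D complete)
Conditions: Dess–Martin periodinane, NaHCO3, CH2Cl2, 0 → 23 °C
Reagents that add atoms: none
Why: Dess–Martin oxidation of the only free (secondary) alcohol under buffered conditions spares the epoxides and the acetate, and no stereocentre is formed.

**Step 10**
Reactants: 19 diepoxy-ene keto acetate
Product: 21 target compound, via trimethylsilyl ether 20 (not isolated)
Conditions: Me3SiOTf (1.2 equiv), 2,6-di-tert-butyl-4-methylpyridine, CH2Cl2, −78 °C; then citric acid, MeOH, 0 °C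
Reagents that add atoms: none
Why: Second biomimetic epoxide-opening/cation–olefin cascade, in which silyl activation of the C2–C3 epoxide, oxepane closure through the epoxonium ion and attack of C11 of the E-alkene on C6 with inversion in a chair transition state set C6 (S) and C11 (R, equatorial chain) with C3 and C7 retained, and the hindered base removes a methyl proton to give the exocyclic alkene before methanolysis frees the C3 alcohol; no nucleophilic alkene remains in the right half to intercept the cation.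

**Compound list**
1 | geranylacetone, (5E)-6,10-dimethylundeca-5,9-dien-2-one | CC(=O)CC/C=C(\C)CCC=C(C)C | starting material
2 | (5S,6S,9S)-5,6:9,10-diepoxy-6,10-dimethylundecan-2-one | CC(=O)CC[C@@H]1O[C@@]1(C)CC[C@@H]1OC1(C)C | intermediate
3 | lithium enolate of 2 at the methyl carbon | [Li]OC(=C)CC[C@@H]1O[C@@]1(C)CC[C@@H]1OC1(C)C | intermediate
4 | Mannich base, (6S,7S,10S)-1-(dimethylamino)-6,7:10,11-diepoxy-7,11-dimethyldodecan-3-one | CN(C)CCC(=O)CC[C@@H]1O[C@@]1(C)CC[C@@H]1OC1(C)C | intermediate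
5 | N-methyl quaternary ammonium iodide of 4 | C[N+](C)(C)CCC(=O)CC[C@@H]1O[C@@]1(C)CC[C@@H]1OC1(C)C.[I-] | intermediate
6 | (6S,7S,10S)-6,7:10,11-diepoxy-7,11-dimethyldodec-1-en-3-one | C=CC(=O)CC[C@@H]1O[C@@]1(C)CC[C@@H]1OC1(C)C | intermediate
7 | (2E,6E)-farnesol | OC/C=C(\C)CC/C=C(\C)CCC=C(C)C | starting material
8 | (2E,6E)-farnesyl bromide | BrC/C=C(\C)CC/C=C(\C)CCC=C(C)C | intermediate
9 | (2E,6E)-farnesyl phenyl sulfone | O=S(=O)(C/C=C(\C)CC/C=C(\C)CCC=C(C)C)c1ccccc1 | intermediate
10 | 1-lithio derivative of 9 | [Li]C(/C=C(\C)CC/C=C(\C)CCC=C(C)C)S(=O)(=O)c1ccccc1 | intermediate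
11 | lithium (Z)-enolate (C10'=C11') of the Michael adduct of 10 and 6 | CC(C)=CCC/C(C)=C/CC/C(C)=C/C(S(=O)(=O)c1ccccc1)C/C=C(\O[Li])CC[C@@H]1O[C@@]1(C)CC[C@@H]1OC1(C)C | intermediate
12 | triethylsilyl (Z)-enol ether of the Michael adduct: Me2C=CH(CH2)2C(Me)=CH(CH2)2C(Me)=CH–CH(SO2Ph)–CH2–CH=C(OSiEt3)–(CH2)2–[(S,S)-epoxide]–(CH2)2–[(S)-epoxide CMe2], C12 epimers | CC(C)=CCC/C(C)=C/CC/C(C)=C/C(S(=O)(=O)c1ccccc1)C/C=C(\O[Si](CC)(CC)CC)CC[C@@H]1O[C@@]1(C)CC[C@@H]1OC1(C)C | intermediate
13 | (3'S,6'S,7'S,11'S) trans-fused 3'-(triethylsilyloxy)oxepane–cyclohexan-10'-one with the 12-(phenylsulfonyl) (E,E)-triene chain at C11' | O=C1CC[C@@H]2OC(C)(C)[C@@H](O[Si](CC)(CC)CC)CC[C@@]2(C)[C@@H]1CC(S(=O)(=O)c1ccccc1)/C=C(\C)CC/C=C(\C)CCC=C(C)C | intermediate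
14 | dichlorocerium 10'-alkoxide (10'R, axial O) of the methyl adduct of 13 | Cl[Ce](Cl)O[C@]1(C)CC[C@@H]2OC(C)(C)[C@@H](O[Si](CC)(CC)CC)CC[C@@]2(C)[C@@H]1CC(S(=O)(=O)c1ccccc1)/C=C(\C)CC/C=C(\C)CCC=C(C)C | intermediate
15 | 10'-acetate 3'-triethylsilyl ether | CC(=O)O[C@]1(C)CC[C@@H]2OC(C)(C)[C@@H](O[Si](CC)(CC)CC)CC[C@@]2(C)[C@@H]1CC(S(=O)(=O)c1ccccc1)/C=C(\C)CC/C=C(\C)CCC=C(C)C | intermediate
16 | (3'S,6'S,7'S,10'R,11'S)-10'-acetoxy-3'-hydroxy bicycle with the sulfonyl triene chain | CC(=O)O[C@]1(C)CC[C@@H]2OC(C)(C)[C@@H](O)CC[C@@]2(C)[C@@H]1CC(S(=O)(=O)c1ccccc1)/C=C(\C)CC/C=C(\C)CCC=C(C)C | intermediate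
17 | (3S,6S,7S)-2,3:6,7-diepoxide of 16, 12-sulfone and C10=C11 retained | CC(=O)O[C@]1(C)CC[C@@H]2OC(C)(C)[C@@H](O)CC[C@@]2(C)[C@@H]1CC(S(=O)(=O)c1ccccc1)/C=C(\C)CC[C@@H]1O[C@@]1(C)CC[C@@H]1OC1(C)C | intermediate
18 | desulfonylated (10E)-diepoxy-ene, 3'-hydroxy 10'-acetate | CC(=O)O[C@]1(C)CC[C@@H]2OC(C)(C)[C@@H](O)CC[C@@]2(C)[C@@H]1CC/C=C(\C)CC[C@@H]1O[C@@]1(C)CC[C@@H]1OC1(C)C | intermediate
19 | 3'-ketone of 18 (right half complete, left half (3S,6S,7S)-diepoxy-10E-ene) | CC(=O)O[C@]1(C)CC[C@@H]2OC(C)(C)C(=O)CC[C@@]2(C)[C@@H]1CC/C=C(\C)CC[C@@H]1O[C@@]1(C)CC[C@@H]1OC1(C)C | intermediate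
20 | 3-O-trimethylsilyl ether of the target | C=C1CC[C@@H]2OC(C)(C)[C@@H](O[Si](C)(C)C)CC[C@@]2(C)[C@@H]1CC[C@H]1[C@]2(C)CCC(=O)C(C)(C)O[C@H]2CC[C@@]1(C)OC(C)=O | intermediate
21 | CNP0148623.1, (3S,6S,7S,11R,6'S,7'S,10'R,11'S) | C=C1CC[C@@H]2OC(C)(C)[C@@H](O)CC[C@@]2(C)[C@@H]1CC[C@H]1[C@]2(C)CCC(=O)C(C)(C)O[C@H]2CC[C@@]1(C)OC(C)=O | target

**Totals:** 10 steps; longest linear sequence 9 steps (1 → 2 → 6 → 12 → 13 → 16 → 17 → 18 → 19 → 21).

**Steps most likely to fail and fallbacks**

Step 4. The adduct still carries an acidic C12–H next to the sulfone, so the enolate may be protonated internally before it is silylated, which would lose the regiodefined enol ether; 1,2-addition is a lesser risk. The fallback sets out from 9 (with 6) and comes back at 16. Compound 9 is lithiated and C-silylated with Me3SiCl to the α-trimethylsilyl sulfone F1, which has a single acidic hydrogen left. F1 is deprotonated with n-BuLi, added to 6 and trapped with Et3SiCl to give the silyl enol ether F2, which has no C12–H and cannot shuffle a proton. Catalytic Et3SiOTf converts F2 into the bicyclic ketone F3. MeLi/CeCl3 followed by Ac2O gives the acetate F4. Bu4NF buffered with AcOH then cleaves both the O–SiEt3 group and the α-sulfonyl C–SiMe3 bond to give 16.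

Step 8. The allylic hydrogenolysis may transpose the alkene or be slow at the hindered secondary sulfone, and it runs beside two epoxides. The fallback sets out from 17 and comes back at 21; it postpones sulfone removal until C12 is no longer allylic and keeps the ketone out of the reduction. Compound 17 is acetylated (Ac2O, pyridine) to the diacetate F5. F5 is cyclised with t-BuMe2SiOTf and 2,6-di-tert-butyl-4-methylpyridine, the sulfone-bearing alkene serving as a slower terminator, to the tetracyclic sulfone F6. SmI2 with HMPA removes the now saturated secondary sulfone to give the diacetate F7. K2CO3 in MeOH cleaves only the secondary acetate to give the hydroxy acetate F8. Dess–Martin oxidation gives the silyl ether ketone F9, and HF·pyridine gives 21.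

Step 10. Proton loss may give endocyclic alkene isomers besides the exocyclic one, and the tertiary acetate may ionise under the silyl triflate. The fallback sets out from 19 and comes back at 21; it ends the cascade by anion capture. SnCl4 in CH2Cl2 at −78 °C promotes the same epoxonium/cation–olefin sequence, and anti addition of chloride gives the tertiary chloride F10 with equatorial chlorine and axial methyl. An equatorial leaving group has no antiperiplanar ring hydrogen, so E2 with DBU in toluene at 80 °C can take only a methyl hydrogen and gives the exocyclic alkene 21.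

**Further compounds**
F1 | step 4 | (2E,6E)-1-(phenylsulfonyl)-1-(trimethylsilyl)farnesane-2,6,10-triene (α-trimethylsilyl sulfone) | C[Si](C)(C)C(/C=C(\C)CC/C=C(\C)CCC=C(C)C)S(=O)(=O)c1ccccc1
F2 | step 4 | 12-trimethylsilyl analogue of 12 | CC(C)=CCC/C(C)=C/CC/C(C)=C/C([Si](C)(C)C)(S(=O)(=O)c1ccccc1)C/C=C(\O[Si](CC)(CC)CC)CC[C@@H]1O[C@@]1(C)CC[C@@H]1OC1(C)C
F3 | step 4 | 12-trimethylsilyl analogue of 13 | O=C1CC[C@@H]2OC(C)(C)[C@@H](O[Si](CC)(CC)CC)CC[C@@]2(C)[C@@H]1CC([Si](C)(C)C)(S(=O)(=O)c1ccccc1)/C=C(\C)CC/C=C(\C)CCC=C(C)C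
F4 | step 4 | 12-trimethylsilyl analogue of 15 | CC(=O)O[C@]1(C)CC[C@@H]2OC(C)(C)[C@@H](O[Si](CC)(CC)CC)CC[C@@]2(C)[C@@H]1CC([Si](C)(C)C)(S(=O)(=O)c1ccccc1)/C=C(\C)CC/C=C(\C)CCC=C(C)C
F5 | step 8 | 3'-O-acetate of 17 (diacetate, diepoxy allylic sulfone) | CC(=O)O[C@]1(C)CC[C@@H]2OC(C)(C)[C@@H](OC(C)=O)CC[C@@]2(C)[C@@H]1CC(S(=O)(=O)c1ccccc1)/C=C(\C)CC[C@@H]1O[C@@]1(C)CC[C@@H]1OC1(C)C
F6 | step 8 | tetracyclic 12-(phenylsulfonyl) 3-O-tert-butyldimethylsilyl 3',10'-diacetate | C=C1CC[C@@H]2OC(C)(C)[C@@H](O[Si](C)(C)C(C)(C)C)CC[C@@]2(C)[C@@H]1C(S(=O)(=O)c1ccccc1)C[C@H]1[C@]2(C)CC[C@H](OC(C)=O)C(C)(C)O[C@H]2CC[C@@]1(C)OC(C)=O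
F7 | step 8 | desulfonylated tetracyclic 3-O-tert-butyldimethylsilyl 3',10'-diacetate | C=C1CC[C@@H]2OC(C)(C)[C@@H](O[Si](C)(C)C(C)(C)C)CC[C@@]2(C)[C@@H]1CC[C@H]1[C@]2(C)CC[C@H](OC(C)=O)C(C)(C)O[C@H]2CC[C@@]1(C)OC(C)=O
F8 | step 8 | 3'-hydroxy 10'-acetate 3-O-tert-butyldimethylsilyl ether | C=C1CC[C@@H]2OC(C)(C)[C@@H](O[Si](C)(C)C(C)(C)C)CC[C@@]2(C)[C@@H]1CC[C@H]1[C@]2(C)CC[C@H](O)C(C)(C)O[C@H]2CC[C@@]1(C)OC(C)=O
F9 | step 8 | 3-O-tert-butyldimethylsilyl ether of the target | C=C1CC[C@@H]2OC(C)(C)[C@@H](O[Si](C)(C)C(C)(C)C)CC[C@@]2(C)[C@@H]1CC[C@H]1[C@]2(C)CCC(=O)C(C)(C)O[C@H]2CC[C@@]1(C)OC(C)=O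
F10 | step 10 | 10-chloro-10-methyl analogue of the target (equatorial Cl, axial methyl) | C[C@]1(Cl)CC[C@@H]2OC(C)(C)[C@@H](O)CC[C@@]2(C)[C@@H]1CC[C@H]1[C@]2(C)CCC(=O)C(C)(C)O[C@H]2CC[C@@]1(C)OC(C)=O
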